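**Retrosynthetic overview**

1. The target flavanone is opened at the O1–C2 bond of ring C; an asymmetric 6-endo oxa-Michael closure of the 2',4'-dihydroxy-3',5'-diprenylchalcone sets C2 last.
2. Feature used (flavanone numbering): ring A together with C4 is a folded tetraketide in which C4, C8a and C7 are ketone carbons, C5 is an aldehyde-level carbon and C6 and C8 carry the two prenyl groups. Cutting C4a–C5 unfolds the chalcone into a 3,5-diprenyl-4-pyranone that bears the C4a–C4 styryl ketone chain at its position 2.
3. That pyranone comes from 2-methyl-3,5-diprenyl-4-pyranone and a chromenylacrylic Weinreb amide by lateral acylation. The methylpyranone comes from the symmetric bis(homoprenyl) ketone (acetonedicarboxylate plus two prenyl bromides) by formylation, dianion acetylation and cyclodehydration.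
4. The Weinreb amide comes from 2,2-dimethylchromene-6-carbaldehyde (4-hydroxybenzaldehyde, propargyl ether, Claisen cyclisation) by Horner–Wadsworth–Emmons olefination.
5. Ring order: the 4-pyranone and the pyran ring of the chromene first, then carbocyclic ring A out of the pyranone, then ring C.

Key step: step 9

Remark: atom labels C2 to C8a follow the flavanone numbering of the target.
Assumption: the quinidine-derived aminothiourea is taken to close ring C on the face of C2 that gives the 2S centre, by analogy with the facial preference of this catalyst family in conjugate additions to chalcones; should the opposite sense be found, its quinine-derived pseudoenantiomer is used in the same step.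

**Route**

Step 1
Reactants: 1 dimethyl 1,3-acetonedicarboxylate; 2 prenyl bromide (1-bromo-3-methylbut-2-ene)
Product: 4 dimethyl 2,4-bis(3-methylbut-2-enyl)-3-oxopentanedioate (mixture of diastereomers), via monoprenyl keto diester 3 (not isolated)
Conditions: NaH (2 × 1.05 equiv), 2 (2 × 1.05 equiv), THF, 0 °C to rt, base and bromide added in two alternating portions
Reagents that add atoms: prenyl bromide, second equivalent of 2 (CC(C)=CCBr)
Why: Twofold acetoacetic-ester-type C-alkylation of the doubly activated keto diester, each prenyl group coming from one equivalent of 2; in monoprenyl intermediate 3 the unsubstituted methylene is the more acidic site, so the second prenyl group should enter at the other α-carbon, and the two centres formed are lost in step 2.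

Step 2
Reactants: 4 dimethyl 2,4-bis(3-methylbut-2-enyl)-3-oxopentanedioate
Product: 6 2,10-dimethylundeca-2,9-dien-6-one, via keto diacid 5 (not isolated)
Conditions: NaOH (aq., 1 M, 4 equiv), MeOH, rt to 50 °C; then HCl (aq., 1 M) to pH 3, 50 °C
Reagents that add atoms: none
Why: Saponification followed by double decarboxylation of the β-keto diacid (ketone cleavage of an acetoacetic ester), under dilute acid and moderate heat that the trisubstituted alkenes should tolerate.

Step 3
Reactants: 6 2,10-dimethylundeca-2,9-dien-6-one; 7 ethyl formate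
Product: 8 (5Z)-5-(hydroxymethylidene)-2,10-dimethylundeca-2,9-dien-6-one (chelated enol of the β-keto aldehyde)
Conditions: NaH (1.5 equiv), HCO2Et (3 equiv), EtOH (cat.), THF, 0 °C to rt; then HCl (aq., 1 M), 0 °C
Reagents that add atoms: none
Why: Crossed Claisen formylation of a ketone whose two α-methylenes are equivalent; the product is held as its sodium enolate, which blocks a second formylation.

Step 4
Reactants: 8 (5Z)-5-(hydroxymethylidene)-2,10-dimethylundeca-2,9-dien-6-one; 9 N-methoxy-N-methylacetamide
Product: 11 2-methyl-3,5-bis(3-methylbut-2-enyl)-4H-pyran-4-one, via dioxohexanal 10 (not isolated)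
Conditions: LiN(i-Pr)2 (2.1 equiv), THF, −78 to 0 °C; 9 (1.2 equiv), −78 °C to rt; HCl (aq., 1 M) work-up; then p-TsOH·H2O (5 mol %), CH2Cl2, rt
Reagents that add atoms: none
Why: The dianion of the β-keto aldehyde is acylated at its more basic α'-carbon by the Weinreb amide, whose chelated adduct prevents over-reaction, and the released 3,5-dioxo aldehyde closes by hemiacetal formation and dehydration to the 4-pyranone under acid mild enough for the prenyl groups (dianion acylation and cyclodehydration of a 1,3,5-tricarbonyl compound).

Step 5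
Reactants: 12 4-hydroxybenzaldehyde; 13 3-chloro-3-methylbut-1-yne
Product: 14 4-[(2-methylbut-3-yn-2-yl)oxy]benzaldehyde
Conditions: K2CO3 (2 equiv), KI (10 mol %), CuI (5 mol %), acetone, reflux
Reagents that add atoms: none
Why: Copper-assisted O-alkylation of the phenoxide by the tertiary propargylic chloride, the standard entry to aryl 1,1-dimethylpropargyl ethers.

Step 6
Reactants: 14 4-[(2-methylbut-3-yn-2-yl)oxy]benzaldehyde
Product: 15 2,2-dimethyl-2H-chromene-6-carbaldehyde
Conditions: PhNEt2, 190 °C
Reagents that add atoms: none
Why: Aromatic propargyl Claisen rearrangement, enolisation, 1,5-hydrogen shift and oxa-6π electrocyclisation give the 2,2-dimethylchromene; the two ortho positions are equivalent, so one regioisomer is expected.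

Step 7
Reactants: 15 2,2-dimethyl-2H-chromene-6-carbaldehyde; 16 diethyl {2-[methoxy(methyl)amino]-2-oxoethyl}phosphonate
Product: 17 (2E)-3-(2,2-dimethyl-2H-chromen-6-yl)-N-methoxy-N-methylprop-2-enamide
Conditions: NaH (1.2 equiv), 16 (1.2 equiv), THF, 0 °C to rt
Reagents that add atoms: none
Why: Horner–Wadsworth–Emmons olefination with an amide-stabilised phosphonate, which should give the E-alkene through the reversible, thermodynamically controlled addition step.

Step 8
Reactants: 11 2-methyl-3,5-bis(3-methylbut-2-enyl)-4H-pyran-4-one; 17 (2E)-3-(2,2-dimethyl-2H-chromen-6-yl)-N-methoxy-N-methylprop-2-enamide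
Product: 18 2-[(3E)-4-(2,2-dimethyl-2H-chromen-6-yl)-2-oxobut-3-enyl]-3,5-bis(3-methylbut-2-enyl)-4H-pyran-4-one
Conditions: 11 (1.2 equiv), LiN(SiMe3)2 (1.25 equiv), THF, −78 °C; 17 (1.0 equiv), −78 to −20 °C; NH4Cl (aq.)
Reagents that add atoms: none
Why: Lateral acylation of a 2-methyl-4-pyranone: the methyl group is the only vinylogous α-position and is deprotonated selectively, the lithium dienolate reacts at its exocyclic carbon with the amide carbonyl of the electron-rich and therefore poorly Michael-accepting acrylamide, and the chelated adduct releases the ketone only on work-up.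

Step 9
Reactants: 18 2-[(3E)-4-(2,2-dimethyl-2H-chromen-6-yl)-2-oxobut-3-enyl]-3,5-bis(3-methylbut-2-enyl)-4H-pyran-4-one
Product: 20 (2E)-1-[2,4-dihydroxy-3,5-bis(3-methylbut-2-enyl)phenyl]-3-(2,2-dimethyl-2H-chromen-6-yl)prop-2-en-1-one, via methoxymethylene triketone 19 (not isolated)
Conditions: NaOMe (5 equiv), MeOH, argon, 50 °C; then AcOH, 0 °C
Reagents that add atoms: none
Why: Methoxide adds to the unsubstituted ring carbon of the pyranone (pyranone position 6, the future C5), the ring opens by expelling its ring oxygen as the C8a enolate, and the chain appears as 19, the methyl enol ether of the formyl triketone; the C4a methylene, acidified by the C4 and C8a carbonyls, then adds to C5, methoxide leaves, and enolisation of the C7 and C8a carbonyls gives the resorcinol ring. The closest known reaction type is the base-induced recyclisation of 2-(2-oxoalkyl)-4-pyranones, which are masked 3,5,7-triketones, to acylresorcinols, the laboratory form of the aldol folding of a polyketide chain. Ring A closes by a 6-endo-trig addition of the C4a carbanion to C5 of the alkoxymethylene ketone followed by elimination, an aldol-type condensation at the aldehyde oxidation level that forms the C4a–C5 bond. No stereocentre is formed, the epimerisable centre of 19 at C8 becomes an arene carbon, and the E-alkene of the styryl ketone is the stable isomer and should be kept. The step needs carbon closure through C4a to win over re-closure through oxygen: O-closure only returns 18 and is reversible, methoxide attack at pyranone position 2 is likewise unproductive and reversible, whereas C-closure ends in an aromatisation that cannot revert, and C3 is vinylic, so the side chain holds no second carbon acid that could close another ring. Both prenyl groups already sit on C6 and C8, so neither aromatic substitution nor a choice of position on ring A is involved.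

Step 10
Reactants: 20 (2E)-1-[2,4-dihydroxy-3,5-bis(3-methylbut-2-enyl)phenyl]-3-(2,2-dimethyl-2H-chromen-6-yl)prop-2-en-1-one
Product: 21 (2S)-2-(2,2-dimethyl-2H-chromen-6-yl)-7-hydroxy-6,8-bis(3-methylbut-2-enyl)-2,3-dihydro-4H-chromen-4-one (the target flavanone)
Conditions: N-[3,5-bis(trifluoromethyl)phenyl]-N'-[(9R)-6'-methoxycinchonan-9-yl]thiourea (quinidine-derived, 10 mol %), toluene, 0 °C to rt, stopped before equilibration
Reagents that add atoms: none
Why: Asymmetric intramolecular oxa-Michael addition (6-endo-trig) of a 2'-hydroxychalcone under bifunctional catalysis: the thiourea binds the C4 carbonyl while the quinuclidine nitrogen deprotonates the C8a hydroxyl and guides it to one face of C2, so the single stereocentre is set as 2S under catalyst control, and the C7 hydroxyl, which cannot reach C2, remains a spectator.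

**Compound list**

1 | dimethyl 1,3-acetonedicarboxylate (dimethyl 3-oxopentanedioate) | COC(=O)CC(=O)CC(=O)OC | starting material
2 | prenyl bromide (1-bromo-3-methylbut-2-ene) | CC(C)=CCBr | starting material
3 | dimethyl 2-(3-methylbut-2-enyl)-3-oxopentanedioate (monoprenyl keto diester, not isolated, centre not controlled) | COC(=O)CC(=O)C(CC=C(C)C)C(=O)OC | intermediate
4 | dimethyl 2,4-bis(3-methylbut-2-enyl)-3-oxopentanedioate (diastereomer mixture, centres not controlled) | COC(=O)C(CC=C(C)C)C(=O)C(CC=C(C)C)C(=O)OC | intermediate
5 | 2,4-bis(3-methylbut-2-enyl)-3-oxopentanedioic acid (keto diacid, not isolated, centres not controlled) | OC(=O)C(CC=C(C)C)C(=O)C(CC=C(C)C)C(O)=O | intermediate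
6 | 2,10-dimethylundeca-2,9-dien-6-one | CC(C)=CCCC(=O)CCC=C(C)C | intermediate
7 | ethyl formate | CCOC=O | starting material
8 | (5Z)-5-(hydroxymethylidene)-2,10-dimethylundeca-2,9-dien-6-one | O/C=C(\C(=O)CCC=C(C)C)CC=C(C)C | intermediate
9 | N-methoxy-N-methylacetamide | CC(=O)N(C)OC | starting material
10 | 2,4-bis(3-methylbut-2-enyl)-3,5-dioxohexanal (not isolated, epimerisable centres undefined) | O=CC(CC=C(C)C)C(=O)C(CC=C(C)C)C(C)=O | intermediate
11 | 2-methyl-3,5-bis(3-methylbut-2-enyl)-4H-pyran-4-one | CC1=C(CC=C(C)C)C(=O)C(CC=C(C)C)=CO1 | intermediate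
12 | 4-hydroxybenzaldehyde | O=Cc1ccc(O)cc1 | starting material
13 | 3-chloro-3-methylbut-1-yne | CC(C)(Cl)C#C | starting material
14 | 4-[(2-methylbut-3-yn-2-yl)oxy]benzaldehyde | O=Cc1ccc(OC(C)(C)C#C)cc1 | intermediate
15 | 2,2-dimethyl-2H-chromene-6-carbaldehyde | O=Cc1ccc2OC(C)(C)C=Cc2c1 | intermediate
16 | diethyl {2-[methoxy(methyl)amino]-2-oxoethyl}phosphonate | CCOP(=O)(CC(=O)N(C)OC)OCC | starting material
17 | (2E)-3-(2,2-dimethyl-2H-chromen-6-yl)-N-methoxy-N-methylprop-2-enamide | CON(C)C(=O)/C=C/c1ccc2OC(C)(C)C=Cc2c1 | intermediate
18 | 2-[(3E)-4-(2,2-dimethyl-2H-chromen-6-yl)-2-oxobut-3-enyl]-3,5-bis(3-methylbut-2-enyl)-4H-pyran-4-one | CC(C)=CCC1=COC(CC(=O)/C=C/c2ccc3OC(C)(C)C=Cc3c2)=C(CC=C(C)C)C1=O | intermediate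
19 | (8E)-9-(2,2-dimethyl-2H-chromen-6-yl)-1-methoxy-2,4-bis(3-methylbut-2-enyl)nona-1,8-diene-3,5,7-trione (not isolated, enol ether geometry and C4 centre undefined) | COC=C(CC=C(C)C)C(=O)C(CC=C(C)C)C(=O)CC(=O)/C=C/c1ccc2OC(C)(C)C=Cc2c1 | intermediate
20 | (2E)-1-[2,4-dihydroxy-3,5-bis(3-methylbut-2-enyl)phenyl]-3-(2,2-dimethyl-2H-chromen-6-yl)prop-2-en-1-one | CC(C)=CCc1cc(C(=O)/C=C/c2ccc3OC(C)(C)C=Cc3c2)c(O)c(CC=C(C)C)c1O | intermediate
21 | (2S)-2-(2,2-dimethyl-2H-chromen-6-yl)-7-hydroxy-6,8-bis(3-methylbut-2-enyl)-2,3-dihydro-4H-chromen-4-one (the target flavanone) | CC(C)=CCc1cc2c(c(CC=C(C)C)c1O)O[C@H](c1ccc3c(c1)C=CC(C)(C)O3)CC2=O | target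

**Step count**

Total: 10 steps. Longest linear sequence: 7 steps (steps 1, 2, 3, 4, 8, 9, 10); the aldehyde branch (steps 5, 6, 7) joins at step 8.

**Steps most likely to fail**

Step 9. The opened chain may fragment by retro-Claisen cleavage before the C4a–C5 bond forms, or the substrate may rest as its C4a-deprotonated anion and resist methoxide addition, so that the recyclisation stalls. The fallback takes ring A from the aromatic pool instead of building it; it sets out from 2 and 15 and comes back at 20. Commercial 1-(2,4-dihydroxyphenyl)ethanone F1 would be C-prenylated at both free positions flanking the 4-hydroxyl with 2 in aqueous KOH, giving 1-[2,4-dihydroxy-3,5-bis(3-methylbut-2-enyl)phenyl]ethanone F2 after separation from mono- and O-prenylated material. Claisen–Schmidt condensation of F2 with 15 (KOH, EtOH, rt) should then give chalcone 20.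

Step 10. Facial selectivity may be poor or of the wrong sense, and reversible ring opening under the basic catalyst may erode the ee. The fallback replaces asymmetric catalysis by resolution; it sets out from 20 and comes back at 21. Cyclisation of 20 with NaOAc in refluxing EtOH should give the racemic flavanone F3. Kinetic resolution by asymmetric transfer hydrogenation with RuCl[(R,R)-TsDPEN](p-cymene) in HCO2H/Et3N is expected to reduce the 2R enantiomer faster, to the cis alcohol (2R,4R)-2-(2,2-dimethyl-2H-chromen-6-yl)-6,8-bis(3-methylbut-2-enyl)-3,4-dihydro-2H-chromene-4,7-diol F4. F4 is removed by chromatography and the unreacted ketone is 21.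

Step 8. The dienolate may add in conjugate fashion to the acrylamide, or proton transfer may return 11 without acylation. The fallback forms the same bond at the aldehyde oxidation level; it sets out from 15 and 11 and comes back at 18. Wittig reaction of 15 with Ph3P=CHCHO should give (2E)-3-(2,2-dimethyl-2H-chromen-6-yl)prop-2-enal F5. Lithiated 11 (LiN(SiMe3)2, THF, −78 °C) should add 1,2 to F5 to give racemic 2-[(3E)-4-(2,2-dimethyl-2H-chromen-6-yl)-2-hydroxybut-3-enyl]-3,5-bis(3-methylbut-2-enyl)-4H-pyran-4-one F6. Oxidation of F6 with Dess–Martin periodinane (NaHCO3-buffered, CH2Cl2) should give 18.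

**Further compounds**

F1 | step 9 | 1-(2,4-dihydroxyphenyl)ethanone | CC(=O)c1ccc(O)cc1O
F2 | step 9 | 1-[2,4-dihydroxy-3,5-bis(3-methylbut-2-enyl)phenyl]ethanone | CC(=O)c1cc(CC=C(C)C)c(O)c(CC=C(C)C)c1O
F3 | step 10 | racemic 2-(2,2-dimethyl-2H-chromen-6-yl)-7-hydroxy-6,8-bis(3-methylbut-2-enyl)-2,3-dihydro-4H-chromen-4-one | CC(C)=CCc1cc2c(c(CC=C(C)C)c1O)OC(c1ccc3c(c1)C=CC(C)(C)O3)CC2=O
F4 | step 10 | (2R,4R)-2-(2,2-dimethyl-2H-chromen-6-yl)-6,8-bis(3-methylbut-2-enyl)-3,4-dihydro-2H-chromene-4,7-diol | CC(C)=CCc1cc2c(c(CC=C(C)C)c1O)O[C@@H](c1ccc3c(c1)C=CC(C)(C)O3)C[C@H]2O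
F5 | step 8 | (2E)-3-(2,2-dimethyl-2H-chromen-6-yl)prop-2-enal | O=C/C=C/c1ccc2OC(C)(C)C=Cc2c1
F6 | step 8 | racemic 2-[(3E)-4-(2,2-dimethyl-2H-chromen-6-yl)-2-hydroxybut-3-enyl]-3,5-bis(3-methylbut-2-enyl)-4H-pyran-4-one | CC(C)=CCC1=COC(CC(O)/C=C/c2ccc3OC(C)(C)C=Cc3c2)=C(CC=C(C)C)C1=O
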